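**Retrosynthetic overview**

1. The target comes from a cis-(3S,4S)-4-hydroxy-3-methylisochroman-1-one with TIPS ethers on O6 and O8, by 4-O-acetylation, desilylation and selective 6-O-geranylation.
2. That alcohol comes from the racemic 3-methylisochromane-1,4-dione by one asymmetric transfer hydrogenation under dynamic kinetic resolution, which sets C4 and C3 together.
3. The dione comes from a one-pot [4+2] annulation of 5-methoxy-2,4-bis(triisopropylsilyloxy)benzoic acid (a C,O-dinucleophile) with racemic 2-chloro-N-methoxy-N-methylpropanamide (a 1,2-dielectrophile): carboxylate-directed lithiation at C4a–H, acylation (C4a–C4 bond), then carboxylate SN2 at C3 (O2–C3 bond). The lactone ring is the only ring to be formed and it is formed here.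
4. Enabling feature: C4a–H is the only C–H ortho to the C1 carboxyl and lies between it and the C5 methoxy oxygen, so both direct the base there; the same carboxylate oxygen (O2) then sits where a six-membered ring to C3 can close. The C4 carbonyl next to C3–H makes C3 labile, which the reduction exploits.
5. The acid comes from 2,4-dihydroxy-5-methoxybenzaldehyde by bis-silylation and Pinnick oxidation.

Key step: step 4

Remark: ring positions are named throughout by the isochroman-1-one numbering of the target (C1, O2, C3, C4, C4a, C5 to C8, C8a), also in the open precursors; 2,4-dihydroxy-5-methoxybenzaldehyde is assumed to be a purchasable catalogue compound.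

**Route**

Step 1
Reactants: 1 2,4-dihydroxy-5-methoxybenzaldehyde
Product: 2 5-methoxy-2,4-bis(triisopropylsilyloxy)benzaldehyde
Conditions: TIPSOTf (2.3 equiv), 2,6-lutidine (3 equiv), CH2Cl2, 0 °C to rt
Reagents that add atoms: triisopropylsilyl trifluoromethanesulfonate (TIPSOTf), CC(C)[Si](OS(=O)(=O)C(F)(F)F)(C(C)C)C(C)C
Why: Silyl triflate with a hindered pyridine base silylates both phenols, the hydrogen-bonded one included (standard silyl ether formation), and the two bulky TIPS ethers are chosen because they neither direct lithiation nor leave room at C7–H in step 4.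

Step 2
Reactants: 2 5-methoxy-2,4-bis(triisopropylsilyloxy)benzaldehyde
Product: 3 5-methoxy-2,4-bis(triisopropylsilyloxy)benzoic acid
Conditions: NaClO2, NaH2PO4, 2-methyl-2-butene, t-BuOH/THF/H2O, 0 °C to rt
Reagents that add atoms: sodium chlorite (NaClO2), [Na+].[O-]Cl=O
Why: Pinnick oxidation converts the aryl aldehyde to the acid at about pH 4 without touching the silyl ethers, with 2-methyl-2-butene taking up the hypochlorous acid that would otherwise chlorinate the electron-rich ring.

Step 3
Reactants: 4 2-chloropropanoyl chloride (racemic); 5 N,O-dimethylhydroxylamine hydrochloride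
Product: 6 2-chloro-N-methoxy-N-methylpropanamide (racemic)
Conditions: K2CO3 (2.2 equiv), CH2Cl2/H2O, 0 °C
Reagents that add atoms: none
Why: Schotten–Baumann acylation of the hydroxylamine by the acid chloride gives the Weinreb amide, and the inorganic base in a two-phase system avoids the ketene formation that a tertiary amine would cause with an α-chloro acid chloride.

Step 4
Reactants: 3 5-methoxy-2,4-bis(triisopropylsilyloxy)benzoic acid; 6 2-chloro-N-methoxy-N-methylpropanamide
Product: 10 rac-5-methoxy-3-methyl-6,8-bis(triisopropylsilyloxy)isochromane-1,4-dione, via aryllithium carboxylate 7 (not isolated), via tetrahedral adduct 8 (not isolated), via chloroketone carboxylate 9 (not isolated)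
Conditions: 3 added to s-BuLi (2.2 equiv), TMEDA (2.2 equiv), THF, −90 to −78 °C; then 6 (1.3 equiv), −78 to 0 °C; then AcOH (1.1 equiv), H2O, NaI (10 mol %), DMF, 45 °C, same flask
Reagents that add atoms: none
Why: The first equivalent of s-BuLi makes the lithium carboxylate, which holds the TMEDA-complexed second equivalent at C4a–H (the only C–H ortho to C1 and the one also flanked by the C5 methoxy oxygen) to give dianion 7; 7 adds to Weinreb amide 6 (C4a–C4 bond) and stops at the N,O-chelated adduct 8, which the buffered quench collapses to α-chloro ketone 9, whose carboxylate oxygen then displaces chloride at C3 (O2–C3 bond). The closest known reaction types are the carboxylate-directed ortho-lithiation of alkoxybenzoic acids, the Weinreb ketone synthesis with α-chloro amides and the closure of 2-(α-haloacyl)benzoic acids to isochromane-1,4-diones. The lactone ring closes 6-exo-tet by SN2 at a carbon that the adjacent C4 ketone activates, with iodide as nucleophilic catalyst; addition of the carboxylate to the ketone (five-membered pseudo-acid) is reversible and drains into the lactone. C3 is formed racemic and this is intended: lying between the C4 ketone and O2 it is configurationally labile, so no reagent control is spent on it here and step 5 sets it together with C4. The step needs site selectivity in the metalation and chemoselectivity in the acylation: C7–H is walled in by two TIPS ethers that neither bind lithium nor leave room for the base, the carboxylate is inert to the aryllithium, and the chelate 8 prevents a second addition.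

Step 5
Reactants: 10 rac-5-methoxy-3-methyl-6,8-bis(triisopropylsilyloxy)isochromane-1,4-dione
Product: 11 (3S,4S)-4-hydroxy-5-methoxy-3-methyl-6,8-bis(triisopropylsilyloxy)isochroman-1-one (cis)
Conditions: RuCl(p-cymene)[(R,R)-TsDPEN] (2 mol %), HCO2H/Et3N (5:2), DMF, 30 °C
Reagents that add atoms: none
Why: Noyori–Ikariya asymmetric transfer hydrogenation under dynamic kinetic resolution: C3–H, lying between the C4 ketone and O2 (its enol is a 4-hydroxyisocoumarin), should epimerise in the amine/formic acid medium faster than the ketone is reduced, while the (R,R)-catalyst delivers hydride to the C4 face that gives (R)-1-tetralol from 1-tetralone (named 4S here because C3 carries oxygen and outranks C4a) and does so on the C3 epimer that lets it come in anti to the methyl group, so C4 and C3 should be set together as cis-(3S,4S).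

Step 6
Reactants: 11 (3S,4S)-4-hydroxy-5-methoxy-3-methyl-6,8-bis(triisopropylsilyloxy)isochroman-1-one
Product: 12 (3S,4S)-5-methoxy-3-methyl-1-oxo-6,8-bis(triisopropylsilyloxy)isochroman-4-yl acetate
Conditions: Ac2O (1.5 equiv), pyridine, DMAP (5 mol %), CH2Cl2, 0 °C
Reagents that add atoms: acetic anhydride (Ac2O), CC(=O)OC(C)=O
Why: DMAP-catalysed acylation of the secondary benzylic alcohol leaves the C4–O bond and hence the configuration untouched, and it is run under weakly basic conditions directly after step 5 so that the free 4-hydroxy lactone has no chance to translactonise to the five-membered phthalide.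

Step 7
Reactants: 12 (3S,4S)-5-methoxy-3-methyl-1-oxo-6,8-bis(triisopropylsilyloxy)isochroman-4-yl acetate
Product: 13 (3S,4S)-6,8-dihydroxy-5-methoxy-3-methyl-1-oxoisochroman-4-yl acetate
Conditions: Bu4NF (2.2 equiv), AcOH (2.5 equiv), THF, 0 °C
Reagents that add atoms: none
Why: Fluoride cleaves both aryl silyl ethers (Si–F bond formation) while the acetic acid buffer keeps the phenols protonated so that acetate and lactone are not attacked, and since neither phenol is ortho or para to C4a no quinone methide can expel the benzylic acetate.

Step 8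
Reactants: 13 (3S,4S)-6,8-dihydroxy-5-methoxy-3-methyl-1-oxoisochroman-4-yl acetate; 14 geranyl bromide ((2E)-1-bromo-3,7-dimethylocta-2,6-diene)
Product: 15 (3S,4S)-6-[(2E)-3,7-dimethylocta-2,6-dienyloxy]-8-hydroxy-5-methoxy-3-methyl-1-oxoisochroman-4-yl acetate (CNP0251645.1)
Conditions: K2CO3 (1.1 equiv), 14 (1.05 equiv), acetone, rt
Reagents that add atoms: none
Why: Williamson etherification (SN2 at the primary allylic bromide, E geometry untouched) should be selective for the 6-OH, which is para to the lactone carbonyl, more acidic and free, whereas the 8-OH is tied up in a hydrogen bond to the C1 carbonyl, the same selectivity as in 2,4-dihydroxyaryl carbonyl compounds.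

**Compound list**

1 | 2,4-dihydroxy-5-methoxybenzaldehyde | COc1cc(C=O)c(O)cc1O | starting material
2 | 5-methoxy-2,4-bis(triisopropylsilyloxy)benzaldehyde | COc1cc(C=O)c(O[Si](C(C)C)(C(C)C)C(C)C)cc1O[Si](C(C)C)(C(C)C)C(C)C | intermediate
3 | 5-methoxy-2,4-bis(triisopropylsilyloxy)benzoic acid | COc1cc(C(=O)O)c(O[Si](C(C)C)(C(C)C)C(C)C)cc1O[Si](C(C)C)(C(C)C)C(C)C | intermediate
4 | 2-chloropropanoyl chloride (racemic) | CC(Cl)C(=O)Cl | starting material
5 | N,O-dimethylhydroxylamine hydrochloride | CNOC.Cl | starting material
6 | 2-chloro-N-methoxy-N-methylpropanamide (racemic) | CC(Cl)C(=O)N(C)OC | intermediate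
7 | lithium 2-lithio-3-methoxy-4,6-bis(triisopropylsilyloxy)benzoate (aryllithium carboxylate, not isolated) | COc1c([Li])c(C(=O)O[Li])c(O[Si](C(C)C)(C(C)C)C(C)C)cc1O[Si](C(C)C)(C(C)C)C(C)C | intermediate
8 | lithium 2-[2-chloro-1-(lithiooxy)-1-(N-methoxy-N-methylamino)propyl]-3-methoxy-4,6-bis(triisopropylsilyloxy)benzoate (tetrahedral adduct, not isolated) | COc1c(C(O[Li])(N(C)OC)C(C)Cl)c(C(=O)O[Li])c(O[Si](C(C)C)(C(C)C)C(C)C)cc1O[Si](C(C)C)(C(C)C)C(C)C | intermediate
9 | lithium 2-(2-chloropropanoyl)-3-methoxy-4,6-bis(triisopropylsilyloxy)benzoate (racemic chloroketone carboxylate, not isolated) | COc1c(C(=O)C(C)Cl)c(C(=O)O[Li])c(O[Si](C(C)C)(C(C)C)C(C)C)cc1O[Si](C(C)C)(C(C)C)C(C)C | intermediate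
10 | rac-5-methoxy-3-methyl-6,8-bis(triisopropylsilyloxy)isochromane-1,4-dione | COc1c(O[Si](C(C)C)(C(C)C)C(C)C)cc(O[Si](C(C)C)(C(C)C)C(C)C)c2c1C(=O)C(C)OC2=O | intermediate
11 | (3S,4S)-4-hydroxy-5-methoxy-3-methyl-6,8-bis(triisopropylsilyloxy)isochroman-1-one | COc1c(O[Si](C(C)C)(C(C)C)C(C)C)cc(O[Si](C(C)C)(C(C)C)C(C)C)c2c1[C@H](O)[C@H](C)OC2=O | intermediate
12 | (3S,4S)-5-methoxy-3-methyl-1-oxo-6,8-bis(triisopropylsilyloxy)isochroman-4-yl acetate | COc1c(O[Si](C(C)C)(C(C)C)C(C)C)cc(O[Si](C(C)C)(C(C)C)C(C)C)c2c1[C@H](OC(C)=O)[C@H](C)OC2=O | intermediate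
13 | (3S,4S)-6,8-dihydroxy-5-methoxy-3-methyl-1-oxoisochroman-4-yl acetate | COc1c(O)cc(O)c2c1[C@H](OC(C)=O)[C@H](C)OC2=O | intermediate
14 | geranyl bromide, (2E)-1-bromo-3,7-dimethylocta-2,6-diene | BrC/C=C(\C)CCC=C(C)C | starting material
15 | (3S,4S)-6-[(2E)-3,7-dimethylocta-2,6-dienyloxy]-8-hydroxy-5-methoxy-3-methyl-1-oxoisochroman-4-yl acetate | COc1c(OC/C=C(\C)CCC=C(C)C)cc(O)c2c1[C@H](OC(C)=O)[C@H](C)OC2=O | target

**Step count and risks**

Total step count: 8. Longest linear sequence: 7 (steps 1, 2, 4, 5, 6, 7, 8); step 3 is a one-step side branch.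

The three steps most likely to fail:

Step 4. What may go wrong: proton transfer from the acidic α-chloro amide to the hindered aryllithium (returning 3), addition of s-BuLi to the lithium carboxylate, or sluggish displacement at the secondary chloride. The fallback sets out from 3 and separates acylation from ring closure. The same lithiation is followed by acylation with the halogen-free, less acidic N-methoxy-N-methylpropanamide to give 3-methoxy-2-propanoyl-4,6-bis(triisopropylsilyloxy)benzoic acid F1. α-Bromination of the ketone with PhNMe3Br3 in THF at 0 °C gives 2-(2-bromopropanoyl)-3-methoxy-4,6-bis(triisopropylsilyloxy)benzoic acid F2. NaHCO3 in DMF at rt then closes the lactone by the same carboxylate displacement, and the route is rejoined at 10.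

Step 5. What may go wrong: epimerisation at C3 that is slower than reduction (so that the reduction behaves as a kinetic resolution), or erosion of facial control by the C5 methoxy group ortho to the ketone, either of which would give a mixture of stereoisomers. The fallback sets out from 10. Substrate-controlled reduction with LiBH(s-Bu)3 in THF at −78 °C (hydride anti to the C3 methyl group) should give the racemic cis-4-hydroxy-5-methoxy-3-methyl-6,8-bis(triisopropylsilyloxy)isochroman-1-one F3. Enzymatic kinetic resolution with Candida antarctica lipase B and vinyl acetate in MTBE at 30 °C is expected, by the empirical rule for lipase acylation of cyclic benzylic alcohols, to acetylate the (4S) enantiomer. This would give acetate 12 directly and leave (3R,4R)-4-hydroxy-5-methoxy-3-methyl-6,8-bis(triisopropylsilyloxy)isochroman-1-one F4, which is removed by chromatography; the route is rejoined at 12.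

Step 8. What may go wrong: alkylation of both phenols or of the hydrogen-bonded 8-OH, or carbonate-induced loss of the acetate. The fallback sets out from 13 and replaces the base-mediated alkylation by a Mitsunobu etherification with geraniol (PPh3, diisopropyl azodicarboxylate, THF, 0 °C). This redox condensation runs without base and engages the free, more acidic 6-OH; it rejoins the route at 15 and makes no compound outside the list (F0).

Further compounds
F1 | step 4 | 3-methoxy-2-propanoyl-4,6-bis(triisopropylsilyloxy)benzoic acid | COc1c(C(=O)CC)c(C(=O)O)c(O[Si](C(C)C)(C(C)C)C(C)C)cc1O[Si](C(C)C)(C(C)C)C(C)C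
F2 | step 4 | 2-(2-bromopropanoyl)-3-methoxy-4,6-bis(triisopropylsilyloxy)benzoic acid (racemic) | COc1c(C(=O)C(C)Br)c(C(=O)O)c(O[Si](C(C)C)(C(C)C)C(C)C)cc1O[Si](C(C)C)(C(C)C)C(C)C
F3 | step 5 | racemic cis-4-hydroxy-5-methoxy-3-methyl-6,8-bis(triisopropylsilyloxy)isochroman-1-one (1:1 pair of enantiomers) | COc1c(O[Si](C(C)C)(C(C)C)C(C)C)cc(O[Si](C(C)C)(C(C)C)C(C)C)c2c1[C@H](O)[C@H](C)OC2=O.COc1c(O[Si](C(C)C)(C(C)C)C(C)C)cc(O[Si](C(C)C)(C(C)C)C(C)C)c2c1[C@@H](O)[C@@H](C)OC2=O
F4 | step 5 | (3R,4R)-4-hydroxy-5-methoxy-3-methyl-6,8-bis(triisopropylsilyloxy)isochroman-1-one | COc1c(O[Si](C(C)C)(C(C)C)C(C)C)cc(O[Si](C(C)C)(C(C)C)C(C)C)c2c1[C@@H](O)[C@@H](C)OC2=O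
F0 | step 8 | none | none
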